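## Analysis of the target

The target is a flavanone (2-arylchroman-4-one). Ring A is a phloroglucinol ring with free hydroxyls at C5 and C7 and a 3-hydroxy-3-methylbutyl chain at C8. Ring C holds O1, the stereocentre C2, C3H2 and the C4 ketone. Ring B, bound to C2, carries a 2'-hydroxyl and a 2,2-dimethyl-2H-pyran (ring D) fused linearly across C4' (ether oxygen) and C5' (vinyl carbon).

C2 (S) is the only stereocentre, and it is labile. Base opens ring C by E1cB elimination to the 2'-hydroxychalcone, and the ortho and para oxygen donors of ring B weaken the benzylic C2–O1 bond toward acid. The other sensitive groups are the electron-rich styrene-type C=C of ring D (acid, electrophiles, hydrogenation) and the tertiary alcohol, which can ionise or close onto O7 to a chroman.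

Three regiochemical questions make the synthesis hard. The chain must sit at C8 and not C6; the two isomers differ only in which of the two oxygens flanking the acyl-bearing carbon becomes O1. Ring D must be linear and not angular. The labile C2 must be set late.

The plan rests on one feature of ring A. C8a (bearing O1) and C4a (bearing the C4 acyl carbon) are adjacent, with the C5 oxygen next to C4a and the C8 chain next to C8a. This is the pattern left by an unsymmetrical 3-alkoxy-6-alkyl aryne that has inserted into the O–C(acyl) bond of a cinnamic acid.

## Retrosynthetic reasoning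

**26 to 25.** The last operation only unmasks four hydroxyls. All are carried as methoxymethyl ethers because these survive organolithium, fluoride and hydroxide and leave under acid, whereas C2 cannot tolerate base.

**25 to 24.** The O1–C2 bond is cut, since this is the bond the molecule itself opens and closes reversibly. In chalcone 24 only the oxygen destined to become O1 is free, so closure can give only the 8-alkyl flavanone. A chiral bifunctional catalyst has to choose the face of the enone under kinetic control.

**24 to 11 and 21 (through aryne 22).** The C8a–O1 and C4a–C4 bonds are cut together. This joins the two halves, delivers the ortho-hydroxyaryl ketone at the correct oxidation level and decides 8-alkyl against 6-alkyl by the polarisation of the aryne. It avoids a Friedel–Crafts acylation on an acetal-laden ring and any need to tell two phenols apart. Any material that closes to racemic flavanone 23 in the flask is returned to 24 by base.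

**11 back to 5.** The acetal on the side chain of 11 is put on last, from alcohol 10. The aryl–silicon bond of 10 comes from an oxygen-to-carbon silyl shift in the aryllithium derived from bis-silyl ether 7, and the triflate from the phenoxide so formed. Compound 7 comes from bromophenol 6, and 6 from phenol 5 by bromination ortho to the free hydroxyl. The one free phenol of 5 is therefore both the directing group and the future leaving group.

**5 to 1.** The two C–CH3 bonds of the tertiary alcohol are cut, leading to dihydrocoumarin 3, and from there to 2 and 1. The coumarin already contains the three side-chain carbons on the correct ring carbon. Its lactone distinguishes the oxygen that becomes the triflate from the two that stay as acetals, a distinction a symmetric phloroglucinol could not provide.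

**21 to 12, 13 and 20.** The aryl–vinyl bond of 21 is cut to bromochromene 19 and acrylic acid 20 (palladium-catalysed vinylation). Chromene 19 derives from chromanone 15 by way of 16 and 17. Chromanone 15 comes from 4-bromoresorcinol 12 and acid 13. The bromine of 12 blocks one activated position during the annulation and later marks the carbon that carries the side arm, so ring D can only be linear.

## Alternatives that were turned down

**Alternative 1:** Here the C2–C3 bond is cut. A chiral dirhodium tetracarboxylate would decompose the ortho-(arylmethoxy)aryl diazomethyl ketone A1, and the carbene carbon would insert into the benzylic ether C–H bond to give the silyl-protected (2S)-flavanone A2.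
- In favour: ring C and the stereocentre arise in one irreversible, catalyst-controlled C–C bond formation. On this point it is stronger than the chosen route, whose stereocentre is set in a separate and reversible oxa-Michael step.
- Against: the insertion must close a six-membered ring, while the same divalent rhodium carbene can reach the ether oxygen through a five-membered transition state. The resulting oxonium ylide would undergo a [1,2]-shift of the electron-rich benzyl group to a benzofuranone.
- Against: acceptor-only carbenes are unselective, and the chromene C=C and the electron-rich ring B are open to cyclopropanation and Büchner-type addition.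
- Against: A1 requires a hindered 2,6-dioxygenated benzoic acid, diazo chemistry and a separate differentiation of the two ortho oxygens of ring A. Its four silyl ethers would come off under fluoride, which is basic toward C2.
- In its place the chosen route offers a union in which regiochemistry and oxidation level are settled in the coupling itself, with no diazo compound.

**Alternative 2:** Here C4–C3 and O1–C2 are cut. A chiral BINOL-derived phosphoric acid would ionise the ring A ortho-hydroxybenzyl alcohol A3 to its ortho-quinone methide, which would add to the ring B ortho-hydroxystyrene A4 and give the (2S)-flavan A5.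
- In favour: two bonds, ring C, the union of both halves and the stereocentre in one step. In convergency and stereocontrol at the ring-forming stage this is at least equal to the chosen route.
- Against: A5 has a methylene at C4. The ketone would have to be introduced afterwards by benzylic oxidation, in competition with hydride abstraction at C2 (benzylic to the more electron-rich ring B and alpha to O1) and with oxidation of the free 2'-phenol and the chromene. This would cost protection, two oxidation stages and deprotection.
- Against: the unsubstituted methide from A3 is prone to self-condensation.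
- The chosen route forms C4 as a ketone in the coupling and needs no redox adjustment.

**Alternative 3:** Here ring D is cut at C5'–CH and O–C(CH3)2. Heating the 4'-O-(1,1-dimethylpropargyl) ether A6 would trigger a [3,3] shift, a hydrogen shift and an oxa-6π electrocyclisation to the chromene A7.
- In favour: the chemistry is familiar and the ring B precursor is simple. The sensitive chromene appears only at the end, so it need not survive coupling steps; on that point it is stronger than the chosen route, in which 19 and 21 carry ring D through a Heck reaction, fluoride at 125 °C and hydroxide.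
- Against: the rearrangement can also end at C3', between the two oxygens, and a bulky 2'-silyl group is only a steric hope for the linear isomer.
- Against: the temperatures needed would act on a finished flavanone with a labile C2 and a free tertiary alcohol.
- Against: the step solves none of the core problems (joining the rings, 8- versus 6-alkyl, C2), which would need another method anyway.
- In the chosen route the linear fusion is fixed by the bromine of 12, and the chromene is inert to base and fluoride.

Key step: step 13

Assumption on the chemistry: the quinidine-derived member of the pseudoenantiomeric pair of cinchona thioureas is taken to give the 2S flavanone. If the sense of induction is the reverse, the quinine-derived catalyst is used in the same way.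

## Route

**Step 1**
Reactants: 1 5,7-dihydroxycoumarin
Product: 2 5,7-bis(methoxymethoxy)-2H-chromen-2-one
Conditions: MOMCl, i-Pr2NEt, DMF, 0 °C to rt
Reagents that add atoms: chloromethyl methyl ether, COCCl
Why: Both phenols are O-alkylated by the chloromethyl ether under amine base (Williamson-type etherification); the acetals are inert to the hydrogenation, Grignard, organolithium, fluoride and hydroxide steps that follow.

**Step 2**
Reactants: 2 5,7-bis(methoxymethoxy)-2H-chromen-2-one
Product: 3 5,7-bis(methoxymethoxy)chroman-2-one
Conditions: H2 (4 atm), 10% Pd/C, EtOAc, rt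
Reagents that add atoms: none
Why: Catalytic hydrogenation saturates the lactone-conjugated C3=C4 bond of the coumarin; the benzene ring and the acetals are not reduced under these mild conditions.

**Step 3**
Reactants: 3 5,7-bis(methoxymethoxy)chroman-2-one
Product: 5 2-(3-hydroxy-3-methylbutyl)-3,5-bis(methoxymethoxy)phenol, via ring-opened methyl ketone 4 (not isolated)
Conditions: MeMgBr (3.5 equiv), THF, 0 °C to rt; aq NH4Cl
Reagents that add atoms: methylmagnesium bromide, C[Mg]Br
Why: Double Grignard addition to the aryl lactone: the first methyl opens the ring to ketone 4 and frees the phenoxide on the future C8a, the second gives the tertiary alkoxide. The lactone thereby marks one of the two oxygens flanking the chain as the future leaving group.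

**Step 4**
Reactants: 5 2-(3-hydroxy-3-methylbutyl)-3,5-bis(methoxymethoxy)phenol
Product: 6 6-bromo-2-(3-hydroxy-3-methylbutyl)-3,5-bis(methoxymethoxy)phenol
Conditions: NBS (1.0 equiv), i-Pr2NH (10 mol %), CH2Cl2, −78 to −20 °C
Reagents that add atoms: N-bromosuccinimide, O=C1CCC(=O)N1Br
Why: Electrophilic aromatic bromination, directed ortho by hydrogen bonding of the free phenol to the N-bromoamine formed in the flask; the only other open carbon lies between two bulkier methoxymethoxy groups. Low temperature and one equivalent should hold it at monobromination.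

**Step 5**
Reactants: 6 6-bromo-2-(3-hydroxy-3-methylbutyl)-3,5-bis(methoxymethoxy)phenol
Product: 7 [6-bromo-3,5-bis(methoxymethoxy)-2-(3-methyl-3-trimethylsilyloxybutyl)phenoxy]trimethylsilane
Conditions: HMDS, TMSCl (cat.), THF, 65 °C; evaporate
Reagents that add atoms: hexamethyldisilazane, C[Si](C)(C)N[Si](C)(C)C
Why: Silylation of the phenol and the tertiary alcohol with a reagent whose only by-product is ammonia; the aryl silyl ether is the silicon donor for the next step and the alkyl silyl ether masks the alcohol toward n-BuLi and Tf2O.

**Step 6**
Reactants: 7 [6-bromo-3,5-bis(methoxymethoxy)-2-(3-methyl-3-trimethylsilyloxybutyl)phenoxy]trimethylsilane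
Product: 10 2-(3-hydroxy-3-methylbutyl)-3,5-bis(methoxymethoxy)-6-(trimethylsilyl)phenyl trifluoromethanesulfonate, via lithium 2-silylphenoxide 8 (not isolated), via silyl ether triflate 9 (not isolated)
Conditions: n-BuLi, THF, −78 °C; Tf2O, −78 °C; then citric acid, MeOH–H2O, rt
Reagents that add atoms: trifluoromethanesulfonic anhydride, O=S(=O)(OS(=O)(=O)C(F)(F)F)C(F)(F)F
Why: Bromine–lithium exchange gives the aryllithium between the silyl ether and the neighbouring acetal; it takes silicon from the adjacent oxygen (retro-Brook 1,3 O-to-C shift) to give phenoxide 8, which is triflated at oxygen to 9. The mild acid wash cleaves only the labile tertiary trimethylsilyl ether.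

**Step 7**
Reactants: 10 2-(3-hydroxy-3-methylbutyl)-3,5-bis(methoxymethoxy)-6-(trimethylsilyl)phenyl trifluoromethanesulfonate
Product: 11 3,5-bis(methoxymethoxy)-2-[3-(methoxymethoxy)-3-methylbutyl]-6-(trimethylsilyl)phenyl trifluoromethanesulfonate
Conditions: MOMCl (excess), i-Pr2NEt, DMAP (cat.), CH2Cl2, 40 °C
Reagents that add atoms: chloromethyl methyl ether, COCCl
Why: Acetal protection of the hindered tertiary alcohol; the aryl–silicon bond and the triflate are inert to amine base. The capped oxygen can no longer attack the aryne of step 13 as an alkoxide.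

**Step 8**
Reactants: 12 4-bromoresorcinol; 13 3-methylbut-2-enoic acid
Product: 15 6-bromo-7-hydroxy-2,2-dimethylchroman-4-one, via acylated enone 14 (not isolated)
Conditions: P2O5, MeSO3H, 70 °C
Reagents that add atoms: none
Why: Friedel–Crafts acylation at the carbon para to one hydroxyl and ortho to the other (the site between the hydroxyls is hindered and the bromine occupies the third activated carbon), then 6-endo oxa-Michael closure of enone 14. The bromine ends up at C6 of the chromanone and fixes the linear fusion of ring D.

**Step 9**
Reactants: 15 6-bromo-7-hydroxy-2,2-dimethylchroman-4-one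
Product: 16 6-bromo-7-(methoxymethoxy)-2,2-dimethylchroman-4-one
Conditions: MOMCl, i-Pr2NEt, CH2Cl2, 0 °C to rt
Reagents that add atoms: chloromethyl methyl ether, COCCl
Why: O-Alkylation of the only phenol, which has to be capped before the Heck, aryne and hydroxide steps.

**Step 10**
Reactants: 16 6-bromo-7-(methoxymethoxy)-2,2-dimethylchroman-4-one
Product: 17 6-bromo-7-(methoxymethoxy)-2,2-dimethylchroman-4-ol (racemic)
Conditions: NaBH4, MeOH–THF, 0 °C
Reagents that add atoms: none
Why: Hydride reduction of the aryl ketone to the benzylic alcohol; aryl bromide and acetal are untouched, and the new centre is removed in the next step.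

**Step 11**
Reactants: 17 6-bromo-7-(methoxymethoxy)-2,2-dimethylchroman-4-ol
Product: 19 6-bromo-7-(methoxymethoxy)-2,2-dimethyl-2H-chromene, via benzylic mesylate 18 (not isolated)
Conditions: MsCl, Et3N, CH2Cl2, 0 °C; then DBU, 40 °C
Reagents that add atoms: none
Why: Mesylate 18, flanked by ortho and para oxygen donors, ionises readily and loses a C3 proton to base (E1-type dehydration). The 2H-chromene forms without the Brønsted acid that would endanger the acetal.

**Step 12**
Reactants: 19 6-bromo-7-(methoxymethoxy)-2,2-dimethyl-2H-chromene; 20 acrylic acid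
Product: 21 (E)-3-[7-(methoxymethoxy)-2,2-dimethyl-2H-chromen-6-yl]acrylic acid
Conditions: Pd(OAc)2 (5 mol %), P(o-tol)3 (10 mol %), Et3N, DMF, 100 °C; citric acid work-up
Reagents that add atoms: none
Why: Mizoroki–Heck reaction: oxidative addition of zerovalent palladium to the C–Br bond, syn insertion of the acrylate and syn β-hydride elimination give the E acid. The electron-rich cis-disubstituted chromene olefin inserts far more slowly than acrylate.

**Step 13**
Reactants: 11 3,5-bis(methoxymethoxy)-2-[3-(methoxymethoxy)-3-methylbutyl]-6-(trimethylsilyl)phenyl trifluoromethanesulfonate; 21 (E)-3-[7-(methoxymethoxy)-2,2-dimethyl-2H-chromen-6-yl]acrylic acid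
Product: 24 (E)-1-{2-hydroxy-4,6-bis(methoxymethoxy)-3-[3-(methoxymethoxy)-3-methylbutyl]phenyl}-3-[7-(methoxymethoxy)-2,2-dimethyl-2H-chromen-6-yl]prop-2-en-1-one, via aryne 22 (not isolated), via racemic flavanone 23 (not isolated)
Conditions: CsF (4 equiv), THF, 125 °C, sealed tube; then KOH, MeOH–H2O, rt; AcOH to pH 6, 0 °C
Reagents that add atoms: none
Why: Fluoride attacks silicon of 11 and triflate leaves from the neighbouring carbon, giving aryne 22 (C4a≡C8a); the caesium carboxylate of 21 adds through oxygen to C8a, the aryl anion formed at C4a closes onto the neighbouring ester carbonyl to a four-membered alkoxide, and this collapses by C–O cleavage to the ketone phenoxide, so the aryne has formally inserted into the O–C(acyl) bond (C8a–O1 and C4a–C4 formed). The closest known reaction type is the fluoride-induced insertion of arynes from ortho-silylaryl triflates into the C–O bond of carboxylic acids to give ortho-hydroxyaryl ketones, which with cinnamic acids can run on to chroman-4-ones. No ring is kept: the four-membered ring is transient, and whatever part of the phenoxide closes by 6-endo-trig oxa-Michael addition to racemic 23 at 125 °C is reopened by E1cB elimination in the hydroxide stage, so that 24 is the single product after cold neutralisation. No stereocentre is set: C2 of 23 is racemic and is erased again, and the E geometry of the enone comes unchanged from 21. The selectivity needed is regiochemical: the inductively withdrawing methoxymethoxy group on C5 distorts 22 so that the nucleophile attacks the distal carbon C8a and the charge develops at C4a beside oxygen, while the C8 chain opposes this only by modest steric hindrance. This one event places O1 next to the chain and so decides 8-alkyl against 6-alkyl. The side-chain oxygen is carried as an acetal because a free alkoxide three atoms from C8 would close a chroman on the aryne; surplus 21 leaves as its salt in the basic wash.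

**Step 14**
Reactants: 24 (E)-2'-hydroxychalcone, tetrakis(methoxymethyl) protected
Product: 25 (2S)-5,7-bis(methoxymethoxy)-8-[3-(methoxymethoxy)-3-methylbutyl]-2-[7-(methoxymethoxy)-2,2-dimethyl-2H-chromen-6-yl]chroman-4-one
Conditions: 1-[3,5-bis(trifluoromethyl)phenyl]-3-(9-deoxy-epi-quinidin-9-yl)thiourea (20 mol %), toluene, 0 °C to rt
Reagents that add atoms: none
Why: Intramolecular oxa-Michael addition (6-endo-trig) under bifunctional catalysis: the quinuclidine nitrogen deprotonates the only free phenol while the thiourea hydrogen-bonds the enone carbonyl, so the phenoxide is delivered to one face of the β-carbon and C2 is set as S by the catalyst. The reaction is run under kinetic control in a non-polar solvent and stopped before the reverse reaction erodes the selectivity.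

**Step 15**
Reactants: 25 (2S)-flavanone, tetrakis(methoxymethyl) protected
Product: 26 (2S)-5,7-dihydroxy-8-(3-hydroxy-3-methylbutyl)-2-(7-hydroxy-2,2-dimethyl-2H-chromen-6-yl)chroman-4-one
Conditions: HCl (aq, 3 M)–MeOH–THF, 35–40 °C
Reagents that add atoms: none
Why: Acid-catalysed transacetalisation to methanol removes the four methoxymethyl groups as dimethoxymethane; no base touches C2. Dilute acid at modest temperature is chosen to spare the chromene, the tertiary alcohol and the benzylic C2–O1 bond.

## Compound list

1 | 5,7-dihydroxycoumarin | O=c1ccc2c(O)cc(O)cc2o1 | starting material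
2 | 5,7-bis(methoxymethoxy)-2H-chromen-2-one | O=c1ccc2c(OCOC)cc(OCOC)cc2o1 | intermediate
3 | 5,7-bis(methoxymethoxy)chroman-2-one | O=C1CCc2c(OCOC)cc(OCOC)cc2O1 | intermediate
4 | 4-[2-hydroxy-4,6-bis(methoxymethoxy)phenyl]butan-2-one (present as its magnesium phenoxide) | CC(=O)CCc1c(O)cc(OCOC)cc1OCOC | intermediate
5 | 2-(3-hydroxy-3-methylbutyl)-3,5-bis(methoxymethoxy)phenol | CC(C)(O)CCc1c(O)cc(OCOC)cc1OCOC | intermediate
6 | 6-bromo-2-(3-hydroxy-3-methylbutyl)-3,5-bis(methoxymethoxy)phenol | CC(C)(O)CCc1c(O)c(Br)c(OCOC)cc1OCOC | intermediate
7 | [6-bromo-3,5-bis(methoxymethoxy)-2-(3-methyl-3-trimethylsilyloxybutyl)phenoxy]trimethylsilane | CC(C)(O[Si](C)(C)C)CCc1c(O[Si](C)(C)C)c(Br)c(OCOC)cc1OCOC | intermediate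
8 | lithium 3,5-bis(methoxymethoxy)-2-(3-methyl-3-trimethylsilyloxybutyl)-6-(trimethylsilyl)phenoxide | CC(C)(O[Si](C)(C)C)CCc1c([O-])c([Si](C)(C)C)c(OCOC)cc1OCOC.[Li+] | intermediate
9 | 3,5-bis(methoxymethoxy)-2-(3-methyl-3-trimethylsilyloxybutyl)-6-(trimethylsilyl)phenyl trifluoromethanesulfonate | CC(C)(O[Si](C)(C)C)CCc1c(OS(=O)(=O)C(F)(F)F)c([Si](C)(C)C)c(OCOC)cc1OCOC | intermediate
10 | 2-(3-hydroxy-3-methylbutyl)-3,5-bis(methoxymethoxy)-6-(trimethylsilyl)phenyl trifluoromethanesulfonate | CC(C)(O)CCc1c(OS(=O)(=O)C(F)(F)F)c([Si](C)(C)C)c(OCOC)cc1OCOC | intermediate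
11 | 3,5-bis(methoxymethoxy)-2-[3-(methoxymethoxy)-3-methylbutyl]-6-(trimethylsilyl)phenyl trifluoromethanesulfonate | CC(C)(OCOC)CCc1c(OCOC)cc(OCOC)c([Si](C)(C)C)c1OS(=O)(=O)C(F)(F)F | intermediate
12 | 4-bromoresorcinol (4-bromobenzene-1,3-diol) | Oc1ccc(Br)c(O)c1 | starting material
13 | 3-methylbut-2-enoic acid | CC(C)=CC(=O)O | starting material
14 | 1-(5-bromo-2,4-dihydroxyphenyl)-3-methylbut-2-en-1-one | CC(C)=CC(=O)c1cc(Br)c(O)cc1O | intermediate
15 | 6-bromo-7-hydroxy-2,2-dimethylchroman-4-one | CC1(C)CC(=O)c2cc(Br)c(O)cc2O1 | intermediate
16 | 6-bromo-7-(methoxymethoxy)-2,2-dimethylchroman-4-one | CC1(C)CC(=O)c2cc(Br)c(OCOC)cc2O1 | intermediate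
17 | 6-bromo-7-(methoxymethoxy)-2,2-dimethylchroman-4-ol (racemic) | CC1(C)CC(O)c2cc(Br)c(OCOC)cc2O1 | intermediate
18 | 6-bromo-7-(methoxymethoxy)-2,2-dimethylchroman-4-yl methanesulfonate (racemic) | CC1(C)CC(OS(C)(=O)=O)c2cc(Br)c(OCOC)cc2O1 | intermediate
19 | 6-bromo-7-(methoxymethoxy)-2,2-dimethyl-2H-chromene | CC1(C)C=Cc2cc(Br)c(OCOC)cc2O1 | intermediate
20 | acrylic acid | C=CC(=O)O | starting material
21 | (E)-3-[7-(methoxymethoxy)-2,2-dimethyl-2H-chromen-6-yl]acrylic acid | OC(=O)/C=C/c1cc2c(cc1OCOC)OC(C)(C)C=C2 | intermediate
22 | 1,2-didehydro-4,6-bis(methoxymethoxy)-3-[3-(methoxymethoxy)-3-methylbutyl]benzene (aryne) | CC(C)(OCOC)CCC1=C(OCOC)C=C(OCOC)C#C1 | intermediate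
23 | racemic 5,7-bis(methoxymethoxy)-8-[3-(methoxymethoxy)-3-methylbutyl]-2-[7-(methoxymethoxy)-2,2-dimethyl-2H-chromen-6-yl]chroman-4-one | CC(C)(OCOC)CCc1c(OCOC)cc(OCOC)c2c1OC(c1cc3c(cc1OCOC)OC(C)(C)C=C3)CC2=O | intermediate
24 | (E)-1-{2-hydroxy-4,6-bis(methoxymethoxy)-3-[3-(methoxymethoxy)-3-methylbutyl]phenyl}-3-[7-(methoxymethoxy)-2,2-dimethyl-2H-chromen-6-yl]prop-2-en-1-one | CC(C)(OCOC)CCc1c(OCOC)cc(OCOC)c(C(=O)/C=C/c2cc3c(cc2OCOC)OC(C)(C)C=C3)c1O | intermediate
25 | (2S)-5,7-bis(methoxymethoxy)-8-[3-(methoxymethoxy)-3-methylbutyl]-2-[7-(methoxymethoxy)-2,2-dimethyl-2H-chromen-6-yl]chroman-4-one | CC(C)(OCOC)CCc1c(OCOC)cc(OCOC)c2c1O[C@H](c1cc3c(cc1OCOC)OC(C)(C)C=C3)CC2=O | intermediate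
26 | (2S)-5,7-dihydroxy-8-(3-hydroxy-3-methylbutyl)-2-(7-hydroxy-2,2-dimethyl-2H-chromen-6-yl)chroman-4-one | CC(C)(O)CCc1c(O)cc(O)c2c1O[C@H](c1cc3c(cc1O)OC(C)(C)C=C3)CC2=O | target

## Step count and least certain steps

Total step count: 15. Longest linear sequence: 10 steps (steps 1 to 7, then 13 to 15). The ring B branch (steps 8 to 12) is 5 steps to the point of convergence.

**Step 13 (key step).**
- What may go wrong: addition of the carboxylate at the wrong aryne carbon if the steric push of the C8 chain outweighs the polarisation by the C5 oxygen.
- Protonation of the aryl anion before it reaches the ester carbonyl, ending in simple O-arylation of the acid.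
- Capture of the aryne by the side-chain acetal oxygen with loss of the methoxymethyl cation.
- A second arylation of the product phenoxide.
- Fallback (sets out from 6 and 21, rejoins at 26): the same acyl shift is run stepwise from the bromide, so that the position of bromine fixes the regiochemistry. Phenol 6 is acylated at the phenolic oxygen with 21 (EDC·HCl, DMAP, CH2Cl2; the tertiary alcohol is too hindered to compete) to give the ortho-bromoaryl cinnamate F1. After deprotonation of the tertiary hydroxyl with LiHMDS, bromine–lithium exchange with n-BuLi at −100 °C gives the aryllithium at the future C4a, which attacks the neighbouring ester carbonyl (anionic Fries rearrangement, 1,3 O-to-C acyl shift) to the side-chain hydroxy chalcone F2. No aryne is involved, so the side chain needs no acetal. F2 is closed with the thiourea catalyst of step 14 to the (2S)-flavanone F3, and its three phenolic acetals are removed as in step 15 to give 26.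

**Step 14.**
- What may go wrong: slow closure, because the phenol is hydrogen-bonded to the carbonyl and the β-aryl group is electron-rich.
- Loss of enantiomeric purity through the reverse reaction as the system drifts toward equilibrium.
- Fallback (sets out from 24, rejoins at 25): 24 is closed without stereocontrol (NaOAc, EtOH, reflux) to racemic 23, which is resolved kinetically by asymmetric transfer hydrogenation (RuCl(p-cymene)[(R,R)-TsDPEN], HCO2H–Et3N). By the usual model for aryl ketones this catalyst should reduce the 2R enantiomer faster, to the cis-(2R,4R)-flavan-4-ol F4, and leave 25, which is separated by chromatography. If the opposite enantiomer is consumed, the (S,S) catalyst is used.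

**Step 4.**
- What may go wrong: bromination para to the hydroxyl, at the carbon between the two acetal oxygens, or double bromination of this very electron-rich ring.
- Fallback (sets out from 5, rejoins at 11): the silicon is introduced by directed ortho-metalation. Phenol 5 with isopropyl isocyanate and Et3N gives the aryl N-isopropylcarbamate F5. Its tertiary alcohol is capped (MOMCl, i-Pr2NEt, 40 °C) to give the acetal carbamate F6. N-Silylation in the flask (TBSOTf, TMEDA), lithiation with n-BuLi–TMEDA at −78 °C between the carbamate and the neighbouring acetal, and quenching with TMSCl give, after aqueous NaHSO4, the ortho-silyl carbamate F7. Et2NH and DBU in MeCN at 40 °C release the phenoxide, which is triflated in the same flask with PhNTf2 to 11.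

**Step 15.**
- What may go wrong: partial racemisation by acid-assisted opening of the C2–O1 bond, which the 2'- and 4'-oxygens of ring B facilitate.
- Closure of the freed tertiary alcohol onto O7 to a chroman.
- Addition of methanol to the chromene.
- Incomplete cleavage of the tertiary acetal.
- Fallback (sets out from 23, rejoins at 26): the stereochemical question is moved behind the acid step. Racemic 23, made as in the fallback to step 14, is deprotected under conditions tuned only for chemoselectivity (lower acid strength, longer time) to the racemic flavanone F8, and the enantiomers are separated by preparative chromatography on a polysaccharide chiral phase to give 26.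

**Step 8.**
- What may go wrong: loss or migration of bromine on the resorcinol in the strongly acidic medium, which would destroy the regiochemical marker.
- Fallback (sets out from 12, rejoins at 19): the chromene is annulated directly. Heating 12 with 3-methylbut-2-enal and ethylenediammonium diacetate in toluene (Knoevenagel condensation, then oxa-6π electrocyclisation) should give the bromochromenol F9, which with MOMCl and i-Pr2NEt gives 19.

## Further compounds

F1 | step 13 | 6-bromo-2-(3-hydroxy-3-methylbutyl)-3,5-bis(methoxymethoxy)phenyl (E)-3-[7-(methoxymethoxy)-2,2-dimethyl-2H-chromen-6-yl]acrylate | CC(C)(O)CCc1c(OC(=O)/C=C/c2cc3c(cc2OCOC)OC(C)(C)C=C3)c(Br)c(OCOC)cc1OCOC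
F2 | step 13 | (E)-1-[2-hydroxy-3-(3-hydroxy-3-methylbutyl)-4,6-bis(methoxymethoxy)phenyl]-3-[7-(methoxymethoxy)-2,2-dimethyl-2H-chromen-6-yl]prop-2-en-1-one | CC(C)(O)CCc1c(OCOC)cc(OCOC)c(C(=O)/C=C/c2cc3c(cc2OCOC)OC(C)(C)C=C3)c1O
F3 | step 13 | (2S)-8-(3-hydroxy-3-methylbutyl)-5,7-bis(methoxymethoxy)-2-[7-(methoxymethoxy)-2,2-dimethyl-2H-chromen-6-yl]chroman-4-one | CC(C)(O)CCc1c(OCOC)cc(OCOC)c2c1O[C@H](c1cc3c(cc1OCOC)OC(C)(C)C=C3)CC2=O
F4 | step 14 | (2R,4R)-5,7-bis(methoxymethoxy)-8-[3-(methoxymethoxy)-3-methylbutyl]-2-[7-(methoxymethoxy)-2,2-dimethyl-2H-chromen-6-yl]chroman-4-ol (cis) | CC(C)(OCOC)CCc1c(OCOC)cc(OCOC)c2c1O[C@@H](c1cc3c(cc1OCOC)OC(C)(C)C=C3)C[C@H]2O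
F5 | step 4 | 2-(3-hydroxy-3-methylbutyl)-3,5-bis(methoxymethoxy)phenyl N-isopropylcarbamate | CC(C)(O)CCc1c(OC(=O)NC(C)C)cc(OCOC)cc1OCOC
F6 | step 4 | 3,5-bis(methoxymethoxy)-2-[3-(methoxymethoxy)-3-methylbutyl]phenyl N-isopropylcarbamate | CC(C)(OCOC)CCc1c(OC(=O)NC(C)C)cc(OCOC)cc1OCOC
F7 | step 4 | 3,5-bis(methoxymethoxy)-2-[3-(methoxymethoxy)-3-methylbutyl]-6-(trimethylsilyl)phenyl N-isopropylcarbamate | CC(C)(OCOC)CCc1c(OC(=O)NC(C)C)c([Si](C)(C)C)c(OCOC)cc1OCOC
F8 | step 15 | racemic 5,7-dihydroxy-8-(3-hydroxy-3-methylbutyl)-2-(7-hydroxy-2,2-dimethyl-2H-chromen-6-yl)chroman-4-one | CC(C)(O)CCc1c(O)cc(O)c2c1OC(c1cc3c(cc1O)OC(C)(C)C=C3)CC2=O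
F9 | step 8 | 6-bromo-2,2-dimethyl-2H-chromen-7-ol | CC1(C)C=Cc2cc(Br)c(O)cc2O1
A1 | alternative 1 | 1-{2-[(7-tert-butyldimethylsilyloxy-2,2-dimethyl-2H-chromen-6-yl)methoxy]-4,6-bis(tert-butyldimethylsilyloxy)-3-[3-methyl-3-(triethylsilyloxy)butyl]phenyl}-2-diazoethanone | CC(C)(O[Si](CC)(CC)CC)CCc1c(O[Si](C)(C)C(C)(C)C)cc(O[Si](C)(C)C(C)(C)C)c(C(=O)C=[N+]=[N-])c1OCc1cc2c(cc1O[Si](C)(C)C(C)(C)C)OC(C)(C)C=C2
A2 | alternative 1 | (2S)-5,7-bis(tert-butyldimethylsilyloxy)-2-(7-tert-butyldimethylsilyloxy-2,2-dimethyl-2H-chromen-6-yl)-8-[3-methyl-3-(triethylsilyloxy)butyl]chroman-4-one | CC(C)(O[Si](CC)(CC)CC)CCc1c(O[Si](C)(C)C(C)(C)C)cc(O[Si](C)(C)C(C)(C)C)c2c1O[C@H](c1cc3c(cc1O[Si](C)(C)C(C)(C)C)OC(C)(C)C=C3)CC2=O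
A3 | alternative 2 | 2-(hydroxymethyl)-6-(3-hydroxy-3-methylbutyl)-3,5-bis(methoxymethoxy)phenol | CC(C)(O)CCc1c(OCOC)cc(OCOC)c(CO)c1O
A4 | alternative 2 | 2,2-dimethyl-6-vinyl-2H-chromen-7-ol | C=Cc1cc2c(cc1O)OC(C)(C)C=C2
A5 | alternative 2 | (2S)-2-(7-hydroxy-2,2-dimethyl-2H-chromen-6-yl)-8-(3-hydroxy-3-methylbutyl)-5,7-bis(methoxymethoxy)chroman | CC(C)(O)CCc1c(OCOC)cc(OCOC)c2c1O[C@H](c1cc3c(cc1O)OC(C)(C)C=C3)CC2
A6 | alternative 3 | (2S)-8-(3-hydroxy-3-methylbutyl)-5,7-bis(methoxymethoxy)-2-[4-(2-methylbut-3-yn-2-yloxy)-2-(triisopropylsilyloxy)phenyl]chroman-4-one | CC(C)(O)CCc1c(OCOC)cc(OCOC)c2c1O[C@H](c1ccc(OC(C)(C)C#C)cc1O[Si](C(C)C)(C(C)C)C(C)C)CC2=O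
A7 | alternative 3 | (2S)-2-[2,2-dimethyl-7-(triisopropylsilyloxy)-2H-chromen-6-yl]-8-(3-hydroxy-3-methylbutyl)-5,7-bis(methoxymethoxy)chroman-4-one | CC(C)(O)CCc1c(OCOC)cc(OCOC)c2c1O[C@H](c1cc3c(cc1O[Si](C(C)C)(C(C)C)C(C)C)OC(C)(C)C=C3)CC2=O
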